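The noon run, with 0.080 M of partner on 0.057 M of starting material, raised product from 15 % at 4.00 h to 38 % at 12.0 h, a pace of 0.00164 M h⁻¹.

| flask | starting material | partner | capture agent | free catalyst | remark | time |
|---|---|---|---|---|---|---|
| noon | 0.057 M | 0.080 M | 5.7 mM | 29 µM | run made earlier |  |
| flask | 0.057 M | 0.0399 M | 5.70 mM | 29 µM |  | 5.0 d |

noon run (percent of the starting material charged)

| time / h | product / % | starting material / % |
|---|---|---|
| 2.00 | 3 | 49 |
| 4.00 | 15 | 39 |
| 6.00 | 23 | 35 |
| 8.00 | 26 | 29 |
| 10.0 | 30 | 27 |
| 12.0 | 38 | 27 |

(each reading ± 1.5 percentage points)



- concentration of product at 5.0 d, in M
- concentration of starting material at 5.0 d, in M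
- concentration of trapped intermediate at 5.0 d, in M
- concentration of partner at 5.0 d, in M

Two chemists dispute the flask. The first calls partner the limiting reagent: its charge of 0.0399 M is smaller than the 0.057 M of starting material. At the noon pace that much product takes 24.3 h, and 5.0 d is longer, so he expects 0.0399 M of product and no partner.

The second answers that a pace is not a constant. The flask starts with half the partner of the noon run, and the pace should follow the product of two amounts: partner, and the pool, meaning whatever of the charge is not yet product. I take this side. Between those noon readings the mean pool was 0.0419 M and the mean partner 0.0649 M, which gives 0.603 M⁻¹ h⁻¹. This pace per unit of pool and per unit of partner is the pairing constant, a reading that carries the scatter.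

Integrating this law from the flask's charges, the ratio of pool to partner grows by a factor 3.44 over 5.0 d. My reckoning therefore gives 0.0355 M of product and 0.00440 M of partner left.

The forecast stands on the same side, with its own constant and its own pool. From “Second-order integration over about 118 h” it gives 0.0354 M of product, 0.008 M of starting material, 0.0055 M of trapped intermediate and 0.0045 M of partner.

The flask gives 0.0348 M of product, 0.00751 M of starting material, 0.00345 M of trapped intermediate and 0.00507 M of partner.

    starting material + free catalyst ⇌ free catalyst + open intermediate (K = 1.50, k = 333 M⁻¹ min⁻¹)
    starting material + free catalyst → spent catalyst (k = 0.00160 M⁻¹ min⁻¹)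
    partner + free catalyst + open intermediate → free catalyst + product (k = 630 M⁻² min⁻¹)
    open intermediate + capture agent → trapped intermediate (k = 0.00768 M⁻¹ min⁻¹)

This flask keeps 0.00507 M of partner where the first chemist expected none, and its product of 0.0348 M stands below his 0.0399 M and close to my 0.0355 M. The forecast's trapped intermediate is higher than the flask's, with 39 % of the capture agent still there. The first view gets its region in this same flask at 50.0 d, where partner is down to 1.22 × 10⁻⁵ M and product is 0.0399 M, close to the partner charge. In the neighbouring flask with 0.016 M of partner, the pairing constant gives a factor 19.4 and 0.0154 M of product; that flask holds 0.0152 M.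

(The earlier runs and the new flask were computed with made-up constants; noise was put on by code.)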